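**Plan**

1. Labdane numbering is used: ring A = C1–C5 and C10, ring B = C5–C10, C17 is the methylene on C8, C18 (methyl) and C19 (carboxyl) sit on C4, C20 is the methyl on C10, and C11–C16 is the side chain. The enabling feature is the chain C2(OH)–C1–C10–C9 that ends at the exocyclic C8=C17 bond. The C1–C2 and C9–C10 bonds lie anti across a former C1=C10 double bond, and the methylene marks where an allylsilane ended a cationic cascade.
2. Retrosynthesis: the two esters are unmasked last. C1–C2 and C9–C10 are cut together, which opens rings A and B to an acyclic C2 aldehyde carrying an isopropenyl group (C10=C1) on C5 and a Z-allylsilane (C8=C9, Si on C17). C8–C17 and C7–C8 are then cut (two couplings on a 1,1-dichloroalkene), which separates a C2–C7/C19 lactone from a C8–C15 enoate.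
3. Forward: the lactone fragment (5 steps) and the dichloroalkene (3 steps) are joined at C7–C8. CH2SiMe3 is then placed on C8, the lactone is opened and oxidised to the aldehyde diester, ring A and then ring B close in one operation, and the allyl esters are removed.
4. Stereochemistry: C5 comes from a Rh/BINAP-catalysed isopropenyl transfer. C4 comes from two lactone enolate alkylations anti to the isopropenyl group (two-carbon arm first, methyl second). 13E comes from syn-carbocupration of methyl but-2-ynoate. The Z-allylsilane comes from a trans-selective and then a stereoretentive coupling. C2, C9 and C10 come from the chair–chair cascade under control of C4/C5.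

Key step: step 13

Remark: allyl esters replace methyl esters at C15/C19 in the key-step compounds because the axial, neopentyl C19 methyl ester would resist saponification; the facial sense of step 1 with (S)-BINAP is assumed by analogy with aryl and alkenyl transfer to six-membered enones and lactones, and the ligand antipode is used if the sense proves opposite.

**Route**

Step 1
Reactants: 1 5,6-dihydro-2H-pyran-2-one; 2 potassium trifluoro(prop-1-en-2-yl)borate
Product: 3 (4S)-4-(prop-1-en-2-yl)oxan-2-one
Conditions: [Rh(cod)2]PF6 (3 mol %), (S)-BINAP (3.3 mol %), toluene/H2O 20:1, 105 °C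
Reagents that add atoms: none
Why: Rh/BINAP-catalysed asymmetric conjugate addition of an alkenylboron reagent (Hayashi–Miyaura reaction) to the unsaturated lactone should set C5 (lactone C4) by enantioface selection of the Rh-bound acceptor in the chiral ligand pocket.

Step 2
Reactants: 3 (4S)-4-(prop-1-en-2-yl)oxan-2-one; 4 tert-butyl(2-iodoethoxy)dimethylsilane
Product: 6 (3R,4S)-3-[2-(tert-butyldimethylsilyloxy)ethyl]-4-(prop-1-en-2-yl)oxan-2-one, via lithium enolate 5 (not isolated)
Conditions: LDA, THF, −78 °C; then 4, DMPU, −78 → −30 °C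
Reagents that add atoms: none
Why: SN2 alkylation of the lithium lactone enolate should occur anti to the neighbouring isopropenyl group to give the trans lactone, whose new centre is erased again by the next enolisation.

Step 3
Reactants: 6 (3R,4S)-3-[2-(tert-butyldimethylsilyloxy)ethyl]-4-(prop-1-en-2-yl)oxan-2-one
Product: 8 (3S,4R)-3-[2-(tert-butyldimethylsilyloxy)ethyl]-3-methyl-4-(prop-1-en-2-yl)oxan-2-one, via lithium enolate 7 (not isolated)
Conditions: LDA, THF, −78 °C; MeI, −78 → −40 °C
Reagents that add atoms: iodomethane (CI)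
Why: In this second enolate alkylation iodomethane should attack the tetrasubstituted enolate on the face opposite the isopropenyl group (held pseudoaxial by A(1,2) strain with the side arm), which fixes quaternary C4 with methyl trans and the two-carbon arm cis to isopropenyl.

Step 4
Reactants: 8 (3S,4R)-3-[2-(tert-butyldimethylsilyloxy)ethyl]-3-methyl-4-(prop-1-en-2-yl)oxan-2-one
Product: 10 (3S)-3-[(3R)-5-hydroxy-2-methylpent-1-en-3-yl]-3-methyloxolan-2-one, via δ-lactone alcohol 9 (not isolated)
Conditions: TBAF, THF, 0 °C → rt (cat. DBU if the acyl shift is incomplete); aq. work-up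
Reagents that add atoms: none
Why: Fluoride desilylation frees an alkoxide five atoms from the lactone carbonyl, and intramolecular transesterification (5-exo acyl transfer) should lead to the more stable γ-lactone, which masks C19 and O–C2 together and frees the C7 hydroxyl without touching a stereocentre.

Step 5
Reactants: 10 (3S)-3-[(3R)-5-hydroxy-2-methylpent-1-en-3-yl]-3-methyloxolan-2-one
Product: 11 (3S)-3-[(3R)-5-iodo-2-methylpent-1-en-3-yl]-3-methyloxolan-2-one
Conditions: I2, PPh3, imidazole, CH2Cl2, 0 °C
Reagents that add atoms: iodine (II)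
Why: Appel-type iodination replaces the primary hydroxyl by SN2 displacement of an oxyphosphonium ion and leaves the lactone and the isopropenyl group alone.

Step 6
Reactants: 12 but-3-en-1-ylmagnesium bromide; 13 methyl but-2-ynoate
Product: 16 methyl (2E)-3-methylhepta-2,6-dienoate, via but-3-enylcopper 14 (not isolated), via alkenylcopper adduct 15 (not isolated)
Conditions: CuI (1 equiv), THF, −40 °C; then 13, −78 °C; sat. aq NH4Cl at −78 °C
Reagents that add atoms: none
Why: Syn-carbocupration of the ynoate followed by stereoretentive protonation at low temperature should place the new chain trans to the ester and so fix the 13E enoate geometry.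

Step 7
Reactants: 16 methyl (2E)-3-methylhepta-2,6-dienoate
Product: 18 methyl (2E)-3-methyl-6-oxohex-2-enoate, via diol 17 (not isolated)
Conditions: OsO4 (2 mol %), NaIO4, 2,6-lutidine, dioxane/H2O, rt
Reagents that add atoms: osmium tetroxide (O=[Os](=O)(=O)=O), regenerated by sodium periodate ([Na+].[O-]I(=O)(=O)=O)
Why: Lemieux–Johnson cleavage (dihydroxylation, then glycol cleavage) is selective for the electron-richer monosubstituted terminal alkene over the conjugated trisubstituted enoate.

Step 8
Reactants: 18 methyl (2E)-3-methyl-6-oxohex-2-enoate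
Product: 19 methyl (2E)-7,7-dichloro-3-methylhepta-2,6-dienoate
Conditions: PPh3, CCl4, THF, 60 °C
Reagents that add atoms: carbon tetrachloride (ClC(Cl)(Cl)Cl)
Why: Wittig-type dichloromethylenation by the ylide formed in the flask from PPh3 and CCl4 converts the aldehyde to the 1,1-dichloroalkene under neutral conditions that spare the enoate.

Step 9
Reactants: 11 (3S)-3-[(3R)-5-iodo-2-methylpent-1-en-3-yl]-3-methyloxolan-2-one; 19 methyl (2E)-7,7-dichloro-3-methylhepta-2,6-dienoate
Product: 21 methyl (2E,6Z,10R)-7-chloro-3,11-dimethyl-10-[(3S)-3-methyl-2-oxooxolan-3-yl]dodeca-2,6,11-trienoate, via alkylzinc iodide 20 (not isolated)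
Conditions: Zn dust (BrCH2CH2Br/TMSCl-activated), DMA, 40 °C; then 19, Pd(DPEphos)Cl2 (5 mol %), DMF, 23 °C
Reagents that add atoms: none
Why: Zinc insertion into the primary C–I bond and Negishi coupling, with oxidative addition at the less hindered C–Cl bond trans to the alkyl substituent of the 1,1-dichloroalkene, should give monoalkylation with C7 trans to C11, that is the (Z)-chloroalkene.

Step 10
Reactants: 21 methyl (2E,6Z,10R)-7-chloro-3,11-dimethyl-10-[(3S)-3-methyl-2-oxooxolan-3-yl]dodeca-2,6,11-trienoate; 22 (trimethylsilyl)methylmagnesium chloride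
Product: 24 methyl (2E,6Z,10R)-3,11-dimethyl-10-[(3S)-3-methyl-2-oxooxolan-3-yl]-7-[(trimethylsilyl)methyl]dodeca-2,6,11-trienoate, via (trimethylsilyl)methylzinc chloride 23 (not isolated)
Conditions: ZnCl2, THF, 0 °C; then 21, Pd(t-Bu3P)2 (5 mol %), THF/NMP, 60 °C
Reagents that add atoms: none
Why: Negishi coupling of the remaining alkenyl chloride with the ester-tolerant silylmethylzinc reagent under a bulky electron-rich Pd(0) catalyst proceeds with retention, so CH2SiMe3 ends cis to C11 and the Z-allylsilane results.

Step 11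
Reactants: 24 methyl (2E,6Z,10R)-3,11-dimethyl-10-[(3S)-3-methyl-2-oxooxolan-3-yl]-7-[(trimethylsilyl)methyl]dodeca-2,6,11-trienoate
Product: 26 bis(prop-2-en-1-yl) (2E,6Z,10R,11S)-11-(2-hydroxyethyl)-3,11-dimethyl-10-(prop-1-en-2-yl)-7-[(trimethylsilyl)methyl]dodeca-2,6-dienedioate, via dipotassium dicarboxylate 25 (not isolated)
Conditions: KOH, MeOH/H2O, 50 °C; CO2 (quench of excess base), evaporate; allyl bromide, DMF, 0 °C → rt
Reagents that add atoms: potassium hydroxide ([K+].[OH-]); allyl bromide (C=CCBr)
Why: Saponification opens the γ-lactone and cleaves the methyl ester, and SN2 O-alkylation of both carboxylates with allyl bromide gives the hydroxy diester under near-neutral conditions that should not relactonise it.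

Step 12
Reactants: 26 bis(prop-2-en-1-yl) (2E,6Z,10R,11S)-11-(2-hydroxyethyl)-3,11-dimethyl-10-(prop-1-en-2-yl)-7-[(trimethylsilyl)methyl]dodeca-2,6-dienedioate
Product: 27 bis(prop-2-en-1-yl) (2E,6Z,10R,11S)-3,11-dimethyl-11-(2-oxoethyl)-10-(prop-1-en-2-yl)-7-[(trimethylsilyl)methyl]dodeca-2,6-dienedioate
Conditions: Dess–Martin periodinane, NaHCO3, CH2Cl2, 0 °C (crude 26 used at once)
Reagents that add atoms: none
Why: Buffered Dess–Martin oxidation converts the primary alcohol to the aldehyde without acid that could protodesilylate the allylsilane and removes the hydroxyl before it can attack the C19 ester.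

Step 13
Reactants: 27 bis(prop-2-en-1-yl) (2E,6Z,10R,11S)-3,11-dimethyl-11-(2-oxoethyl)-10-(prop-1-en-2-yl)-7-[(trimethylsilyl)methyl]dodeca-2,6-dienedioate
Product: 28 bis(prop-2-en-1-yl) (2R,4S,5R,9S,10R,13E)-2-hydroxylabda-8(17),13-diene-15,19-dioate
Conditions: MeAlCl2 (3.5 equiv), CH2Cl2, −78 → −40 °C; aq. Rochelle salt
Reagents that add atoms: none
Why: Coordination of MeAlCl2 makes C2 electrophilic enough to be attacked by C1, the CH2 terminus of the isopropenyl group, in a Prins closure of ring A that leaves a tertiary cation at C10; C9, the γ-carbon of the allylsilane, captures this cation and loss of the silyl group from C17 leaves only the C8=C17 alkene. The closest known reaction types are the alkylaluminium-halide-promoted aldehyde-initiated cation–olefin cyclisation and the allylsilane-terminated polyene cyclisation. Ring A closes through a six-membered chair, 6-endo with respect to the C1=C10 alkene (exo at the carbonyl), and ring B through a second chair, 6-endo with respect to the C8=C9 alkene. At C2 the aluminium-bound oxygen takes the equatorial position to avoid the axial C19 ester, which gives the 2α (2R) alcohol; at C10 the chair–chair array fixed by C4/C5 (C6 equatorial, H5 axial, only the ester axial) makes C9 add anti to the new C1–C2 bond, which gives the trans fusion with C20 axial; at C9 the Z-allylsilane geometry places C11 equatorial. The step needs cation capture to outrun proton loss from C20 (ene outcome) and protodesilylation; the excess of proton-scavenging Lewis acid keeps the aluminium alkoxide non-basic and saturates both ester carbonyls, and the nucleophilic allylsilane sits one six-membered transition state from C10.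

Step 14
Reactants: 28 bis(prop-2-en-1-yl) (2R,4S,5R,9S,10R,13E)-2-hydroxylabda-8(17),13-diene-15,19-dioate
Product: 29 hypoxyterpoid A
Conditions: Pd(PPh3)4 (5 mol %), morpholine, THF, rt; dilute HCl work-up
Reagents that add atoms: none
Why: Pd(0)-catalysed deallylation (Tsuji–Trost allyl transfer to morpholine) cleaves both esters through π-allyl complexes, a process that does not depend on access to the shielded axial C19 carbonyl, and leaves the stereocentres, the exocyclic methylene and the enoate untouched.

**Compound list**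

1 | 5,6-dihydro-2H-pyran-2-one | O=C1C=CCCO1 | starting material
2 | potassium trifluoro(prop-1-en-2-yl)borate | C=C(C)[B-](F)(F)F.[K+] | starting material
3 | (4S)-4-(prop-1-en-2-yl)oxan-2-one | O=C1C[C@@H](C(C)=C)CCO1 | intermediate
4 | tert-butyl(2-iodoethoxy)dimethylsilane | CC(C)(C)[Si](C)(C)OCCI | starting material
5 | lithium enolate of 3 | [Li]OC1=C[C@@H](C(C)=C)CCO1 | intermediate (not isolated)
6 | (3R,4S)-3-[2-(tert-butyldimethylsilyloxy)ethyl]-4-(prop-1-en-2-yl)oxan-2-one | O=C1[C@H](CCO[Si](C)(C)C(C)(C)C)[C@@H](C(C)=C)CCO1 | intermediate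
7 | lithium enolate of 6 | [Li]OC1=C(CCO[Si](C)(C)C(C)(C)C)[C@@H](C(C)=C)CCO1 | intermediate (not isolated)
8 | (3S,4R)-3-[2-(tert-butyldimethylsilyloxy)ethyl]-3-methyl-4-(prop-1-en-2-yl)oxan-2-one | O=C1[C@@](C)(CCO[Si](C)(C)C(C)(C)C)[C@@H](C(C)=C)CCO1 | intermediate
9 | (3S,4R)-3-(2-hydroxyethyl)-3-methyl-4-(prop-1-en-2-yl)oxan-2-one | O=C1[C@@](C)(CCO)[C@@H](C(C)=C)CCO1 | intermediate (not isolated)
10 | (3S)-3-[(3R)-5-hydroxy-2-methylpent-1-en-3-yl]-3-methyloxolan-2-one | O=C1OCC[C@@]1(C)[C@@H](C(C)=C)CCO | intermediate
11 | (3S)-3-[(3R)-5-iodo-2-methylpent-1-en-3-yl]-3-methyloxolan-2-one | O=C1OCC[C@@]1(C)[C@@H](C(C)=C)CCI | intermediate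
12 | but-3-en-1-ylmagnesium bromide | C=CCC[Mg]Br | starting material
13 | methyl but-2-ynoate | CC#CC(=O)OC | starting material
14 | but-3-enylcopper | C=CCC[Cu] | intermediate (not isolated)
15 | methyl (2Z)-2-cuprio-3-methylhepta-2,6-dienoate (alkenylcopper adduct) | C=CCC/C(C)=C(/C(=O)OC)[Cu] | intermediate (not isolated)
16 | methyl (2E)-3-methylhepta-2,6-dienoate | C=CCC/C(C)=C/C(=O)OC | intermediate
17 | methyl (2E)-6,7-dihydroxy-3-methylhept-2-enoate (racemic) | OCC(O)CC/C(C)=C/C(=O)OC | intermediate (not isolated)
18 | methyl (2E)-3-methyl-6-oxohex-2-enoate | O=CCC/C(C)=C/C(=O)OC | intermediate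
19 | methyl (2E)-7,7-dichloro-3-methylhepta-2,6-dienoate | ClC(Cl)=CCC/C(C)=C/C(=O)OC | intermediate
20 | iodo{(3R)-4-methyl-3-[(3S)-3-methyl-2-oxooxolan-3-yl]pent-4-en-1-yl}zinc | O=C1OCC[C@@]1(C)[C@@H](C(C)=C)CC[Zn]I | intermediate (not isolated)
21 | methyl (2E,6Z,10R)-7-chloro-3,11-dimethyl-10-[(3S)-3-methyl-2-oxooxolan-3-yl]dodeca-2,6,11-trienoate | O=C1OCC[C@@]1(C)[C@@H](C(C)=C)CC/C(Cl)=C/CC/C(C)=C/C(=O)OC | intermediate
22 | (trimethylsilyl)methylmagnesium chloride | C[Si](C)(C)C[Mg]Cl | starting material
23 | (trimethylsilyl)methylzinc chloride | C[Si](C)(C)C[Zn]Cl | intermediate (not isolated)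
24 | methyl (2E,6Z,10R)-3,11-dimethyl-10-[(3S)-3-methyl-2-oxooxolan-3-yl]-7-[(trimethylsilyl)methyl]dodeca-2,6,11-trienoate | O=C1OCC[C@@]1(C)[C@@H](C(C)=C)CC/C(C[Si](C)(C)C)=C/CC/C(C)=C/C(=O)OC | intermediate
25 | dipotassium (2E,6Z,10R,11S)-11-(2-hydroxyethyl)-3,11-dimethyl-10-(prop-1-en-2-yl)-7-[(trimethylsilyl)methyl]dodeca-2,6-dienedioate | [K+].[K+].[O-]C(=O)[C@@](C)(CCO)[C@@H](C(C)=C)CC/C(C[Si](C)(C)C)=C/CC/C(C)=C/C(=O)[O-] | intermediate (not isolated)
26 | bis(prop-2-en-1-yl) (2E,6Z,10R,11S)-11-(2-hydroxyethyl)-3,11-dimethyl-10-(prop-1-en-2-yl)-7-[(trimethylsilyl)methyl]dodeca-2,6-dienedioate | C=CCOC(=O)[C@@](C)(CCO)[C@@H](C(C)=C)CC/C(C[Si](C)(C)C)=C/CC/C(C)=C/C(=O)OCC=C | intermediate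
27 | bis(prop-2-en-1-yl) (2E,6Z,10R,11S)-3,11-dimethyl-11-(2-oxoethyl)-10-(prop-1-en-2-yl)-7-[(trimethylsilyl)methyl]dodeca-2,6-dienedioate | C=CCOC(=O)[C@@](C)(CC=O)[C@@H](C(C)=C)CC/C(C[Si](C)(C)C)=C/CC/C(C)=C/C(=O)OCC=C | intermediate
28 | bis(prop-2-en-1-yl) (2R,4S,5R,9S,10R,13E)-2-hydroxylabda-8(17),13-diene-15,19-dioate | C=C1CC[C@@H]2[C@](C)(C[C@@H](O)C[C@]2(C)C(=O)OCC=C)[C@H]1CC/C(C)=C/C(=O)OCC=C | intermediate
29 | hypoxyterpoid A, (2R,4S,5R,9S,10R,13E)-2-hydroxylabda-8(17),13-diene-15,19-dioic acid | C=C1CC[C@@H]2[C@](C)(C[C@@H](O)C[C@]2(C)C(=O)O)[C@H]1CC/C(C)=C/C(=O)O | target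

**Step count and risks**

Total steps: 14. Longest linear sequence: 11 (steps 1–5 and 9–14).

The three steps most likely to fail:

Step 13. Once ring A has closed, the C10 cation may lose a proton from C20 (ene outcome) or be intercepted by the axial ester carbonyl before C9 arrives, and traces of protic acid may protodesilylate the allylsilane, so ring B would not form. The fallback changes the initiator from a Lewis-acid-bound aldehyde to an oxocarbenium ion, which carries no aluminium alkoxide placed for proton transfer, and keeps the same two ring closures. It sets out from 27, which is converted with propane-1,3-diol (PPTS, MgSO4, CH2Cl2) into the 1,3-dioxane acetal F1. Treatment with TiCl4 and 2,6-di-tert-butylpyridine in CH2Cl2 at −78 °C (acetal-initiated polyene cyclisation) should give the bicyclic 3-hydroxypropyl ether F2. Dess–Martin oxidation gives the 3-oxopropyl ether F3, and β-elimination with piperidinium acetate releases the C2 alcohol, which brings the route back at 28.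

Step 9. The alkylzinc may fail to discriminate between the two C–Cl bonds or couple twice, or the alkylpalladium intermediate may undergo β-hydride elimination, so the alkene geometry would be mixed or the yield low. The fallback builds the same trisubstituted alkene by olefination instead of cross-coupling. It sets out from 11, which alkylates methylenetriphenylphosphorane (THF, 0 °C) to give the phosphonium iodide F4. Deprotonation (NaHMDS), iodination of the ylide with I2 at −78 °C, a second deprotonation and addition of aldehyde 18 (Stork–Zhao-type α-iodo ylide olefination) should give the (Z)-alkenyl iodide F5, with iodine cis to C11. Coupling of F5 with 23 under the conditions of step 10 returns to the route at 24.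

Step 11. The freed γ-hydroxy ester may close back to the lactone with loss of allyl alcohol during work-up, or the alkoxide may be O-allylated, so that little alcohol reaches the oxidation. The fallback avoids handling the free hydroxy ester. It sets out from 24 and passes through salt 25 as before, but TESCl and imidazole are added to the DMF solution directly after the esterification, which traps the alcohol as the triethylsilyl ether F6. Swern conditions ((COCl)2, DMSO, CH2Cl2, −78 → −30 °C; Et3N) oxidise primary TES ethers directly to aldehydes, which returns to the route at 27.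

**Further compounds**

F1 | step 13 | bis(prop-2-en-1-yl) (2E,6Z,10R,11S)-11-(1,3-dioxan-2-ylmethyl)-3,11-dimethyl-10-(prop-1-en-2-yl)-7-[(trimethylsilyl)methyl]dodeca-2,6-dienedioate | C=CCOC(=O)[C@@](C)(CC1OCCCO1)[C@@H](C(C)=C)CC/C(C[Si](C)(C)C)=C/CC/C(C)=C/C(=O)OCC=C
F2 | step 13 | bis(prop-2-en-1-yl) (2R,4S,5R,9S,10R,13E)-2-(3-hydroxypropoxy)labda-8(17),13-diene-15,19-dioate | C=C1CC[C@@H]2[C@](C)(C[C@@H](OCCCO)C[C@]2(C)C(=O)OCC=C)[C@H]1CC/C(C)=C/C(=O)OCC=C
F3 | step 13 | bis(prop-2-en-1-yl) (2R,4S,5R,9S,10R,13E)-2-(3-oxopropoxy)labda-8(17),13-diene-15,19-dioate | C=C1CC[C@@H]2[C@](C)(C[C@@H](OCCC=O)C[C@]2(C)C(=O)OCC=C)[C@H]1CC/C(C)=C/C(=O)OCC=C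
F4 | step 9 | {(4R)-5-methyl-4-[(3S)-3-methyl-2-oxooxolan-3-yl]hex-5-en-1-yl}triphenylphosphonium iodide | O=C1OCC[C@@]1(C)[C@@H](C(C)=C)CCC[P+](c1ccccc1)(c1ccccc1)c1ccccc1.[I-]
F5 | step 9 | methyl (2E,6Z,10R)-7-iodo-3,11-dimethyl-10-[(3S)-3-methyl-2-oxooxolan-3-yl]dodeca-2,6,11-trienoate | O=C1OCC[C@@]1(C)[C@@H](C(C)=C)CC/C(I)=C/CC/C(C)=C/C(=O)OC
F6 | step 11 | bis(prop-2-en-1-yl) (2E,6Z,10R,11S)-3,11-dimethyl-10-(prop-1-en-2-yl)-11-[2-(triethylsilyloxy)ethyl]-7-[(trimethylsilyl)methyl]dodeca-2,6-dienedioate | C=CCOC(=O)[C@@](C)(CCO[Si](CC)(CC)CC)[C@@H](C(C)=C)CC/C(C[Si](C)(C)C)=C/CC/C(C)=C/C(=O)OCC=C
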